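**Retrosyn­thetic overview**
Feature: ring A reads C1(OMe)–C2(OAr)–C3(Br)–C4(H)–C5(Br)–C6(H). The Br/H/Br/H run C3–C6 is the diene of 3,5-dibromo-2-pyrone, and the oxygenated pair C1/C2 is an alkyne bearing the aryloxy group and boron as a masked hydroxyl.
Disconnections: C1–OMe goes back to C1–OH and then C1–B(pin). C2–C3 and C1–C6 then come from a Diels–Alder reaction with CO2 loss between the pyrone and the (2,4-dibromophenoxy)ethynyl pinacol boronate.
The alkyne comes from 2,4-dibromophenol by O-vinylation, bromine addition, two dehydrobrominations and C–H metalation/borylation. The pyrone comes from coumalic acid in one step.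
Ring order: ring B is bought with both bromines in place. Ring A is the only ring made (step 6) and appears aromatic and fully substituted, so the diaryl ether is never halogenated.

Key step: step 6

Remark: ring B is the 2,4-dibromophenyl ring, and the target has no stereocentre. From compound 3 onward, alkyllithiums, LDA-type amides and NaNH2 are avoided. They would scramble ring B by bromine–metal exchange, by metalation of its C3–H (between two bromines) with halogen migration, or by aryne formation.

**Step 1**
Reactants: 1 coumalic acid (2-oxo-2H-pyran-5-carboxylic acid)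
Product: 2 3,5-dibromo-2H-pyran-2-one
Conditions: NBS (2.5 equiv), LiOAc, MeCN/H2O, rt
Reagents that add atoms: N-bromosuccinimide, O=C1CCC(=O)N1Br
Why: Hunsdiecker-type bromodecarboxylation of the lithium carboxylate at C5 and electrophilic bromination at the nucleophilic C3 of the pyrone take place in one flask with NBS, an established one-step entry to this dibromopyrone.

**Step 2**
Reactants: 3 2,4-dibromophenol; 4 vinyl acetate
Product: 5 2,4-dibromo-1-(ethenyloxy)benzene
Conditions: [Ir(cod)Cl]2 (1 mol %), Na2CO3 (0.6 equiv), PhMe, 100 °C
Reagents that add atoms: none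
Why: Iridium-catalysed transfer vinylation (the phenol adds to coordinated vinyl acetate, acetate leaves, and Na2CO3 takes up the acid) is an established route from phenols to aryl vinyl ethers and needs neither a strong base nor a metal that inserts into aryl C–Br bonds at this temperature.

**Step 3**
Reactants: 5 2,4-dibromo-1-(ethenyloxy)benzene
Product: 7 2,4-dibromo-1-{[(Z)-2-bromoethenyl]oxy}benzene, via 1,2-dibromoethyl ether 6 (not isolated)
Conditions: Br2 (1.0 equiv), ClCH2CH2Cl, −20 °C; then iPr2NEt (1.5 equiv), 80 °C
Reagents that add atoms: bromine, BrBr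
Why: Electrophilic addition of Br2 to the enol ether double bond is far faster than substitution on the doubly deactivated ring B, and the hindered amine then effects the classical dehydrobromination of a 1,2-dibromoethyl ether across its labile alpha C–Br bond, expected mainly as the Z isomer (any E or 1-bromovinyl isomer leads to the same alkyne in step 4, and the stereocentre of racemic 6 is lost).

**Step 4**
Reactants: 7 2,4-dibromo-1-{[(Z)-2-bromoethenyl]oxy}benzene
Product: 8 2,4-dibromo-1-(ethynyloxy)benzene
Conditions: KOtBu (1.3 equiv), THF, −78 → 0 °C; cold pH 7 work-up, basic alumina plug, kept cold in solution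
Reagents that add atoms: none
Why: Anti E2 dehydrobromination of a Z 2-halovinyl ether is the classical route to aryloxyacetylenes, because the vinyl hydrogen on the oxygen-bearing carbon is antiperiplanar to bromide, and KOtBu in cold THF causes neither bromine–metal exchange nor aryne formation on ring B.

**Step 5**
Reactants: 8 2,4-dibromo-1-(ethynyloxy)benzene; 9 2-isopropoxy-4,4,5,5-tetramethyl-1,3,2-dioxaborolane
Product: 12 2-[(2,4-dibromophenoxy)ethynyl]-4,4,5,5-tetramethyl-1,3,2-dioxaborolane, via lithium acetylide 10 (not isolated), via lithium borate complex 11 (not isolated)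
Conditions: LiN(SiMe3)2 (1.05 equiv), THF, −78 °C; 9 (1.1 equiv), −78 °C; HCl in Et2O (1.0 equiv), −78 °C → rt; filtration under Ar
Reagents that add atoms: none
Why: LiN(SiMe3)2 metalates the sp C–H by simple acid–base reaction, cannot exchange aryl bromides and is too weak to remove C3–H of ring B, and the standard alkynyllithium/alkoxyboronate sequence follows (ate complex 11, then release of isopropanol by one equivalent of anhydrous HCl), with 12 used without chromatography.

**Step 6**
Reactants: 2 3,5-dibromo-2H-pyran-2-one; 12 2-[(2,4-dibromophenoxy)ethynyl]-4,4,5,5-tetramethyl-1,3,2-dioxaborolane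
Product: 14 2-[3,5-dibromo-2-(2,4-dibromophenoxy)phenyl]-4,4,5,5-tetramethyl-1,3,2-dioxaborolane, via bridged lactone 13 (not isolated)
Conditions: 12 (1.5 equiv), PhMe, 120 °C, sealed tube, Ar
Reagents that add atoms: none
Why: The oxygen lone pair makes alkyne 12 an electron-rich dienophile whose boron-bearing carbon is the nucleophilic end, so it engages the electron-poor diene C3=C4–C5=C6 of pyrone 2 in a concerted, asynchronous inverse-demand Diels–Alder reaction (C1–C6 bond leading, C2–C3 bond following) to give bridged lactone 13, which expels CO2 by retro-Diels–Alder reaction at the same temperature. The closest known reaction types are the thermal cycloaddition/decarboxylation of 2-pyrones with alkynyl pinacol boronates to aryl boronates and the cycloadditions of 3,5-dibromo-2-pyrone with enol ethers, in which the oxygen-bearing carbon bonds to C3; an oxygen-substituted alkynyl boronate is a new member of the dienophile class, so the orientation is a prediction. Ring A is closed by an intermolecular (4+2) annulation, four carbons (C3–C6) from the pyrone and two (C1, C2) from the alkyne, and irreversible CO2 loss delivers it directly as an arene. The two bridgehead stereocentres of 13 arise as a racemate, fixed relative to each other by the bicycle, and both vanish on aromatisation, so no stereocontrol is needed. The selectivity needed is regiochemical (aryloxy carbon to C3, boron carbon to C6): it is secured by the aryloxy donor, which outweighs the weak pi-acceptor B(pin) and polarises the alkyne in the same direction as boron does, by C6 being the electrophilic terminus of the dienoate, and by sterics, since the bulky B(pin) ends next to C6–H and not next to C3–Br. The aryl group on oxygen has no beta C–H, so the retro-ene fragmentation to a ketene that limits alkyl ynol ethers is closed, and the four C–Br bonds are spectators under metal-free heating.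

**Step 7**
Reactants: 14 2-[3,5-dibromo-2-(2,4-dibromophenoxy)phenyl]-4,4,5,5-tetramethyl-1,3,2-dioxaborolane
Product: 16 3,5-dibromo-2-(2,4-dibromophenoxy)phenol, via aryl pinacol borate 15 (not isolated)
Conditions: NaBO3·4H2O (3 equiv), THF/H2O, rt
Reagents that add atoms: sodium perborate (used as the tetrahydrate), [Na+].[O-]OB=O
Why: In this boronate oxidation the peroxoborate anion adds to boron, the aryl group migrates from boron to oxygen with C1 keeping its place, and borate 15 hydrolyses in the aqueous medium, all under conditions mild enough for the diaryl ether and the four C–Br bonds.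

**Step 8**
Reactants: 16 3,5-dibromo-2-(2,4-dibromophenoxy)phenol
Product: 17 1,5-dibromo-2-(2,4-dibromophenoxy)-3-methoxybenzene (target)
Conditions: MeI (1.5 equiv), K2CO3 (2 equiv), acetone, reflux
Reagents that add atoms: iodomethane, CI
Why: Williamson ether synthesis (SN2 on iodomethane) by the phenoxide of the acidic bromophenol 16, which is the only nucleophilic site in the molecule.

**Compound list**
1 | coumalic acid (2-oxo-2H-pyran-5-carboxylic acid) | O=C(O)C1=COC(=O)C=C1 | starting material
2 | 3,5-dibromo-2H-pyran-2-one | O=C1OC=C(Br)C=C1Br | intermediate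
3 | 2,4-dibromophenol | Oc1ccc(Br)cc1Br | starting material
4 | vinyl acetate | CC(=O)OC=C | starting material
5 | 2,4-dibromo-1-(ethenyloxy)benzene | C=COc1ccc(Br)cc1Br | intermediate
6 | 2,4-dibromo-1-(1,2-dibromoethoxy)benzene (racemic, not isolated) | BrCC(Br)Oc1ccc(Br)cc1Br | intermediate
7 | 2,4-dibromo-1-{[(Z)-2-bromoethenyl]oxy}benzene | Br/C=C\Oc1ccc(Br)cc1Br | intermediate
8 | 2,4-dibromo-1-(ethynyloxy)benzene | C#COc1ccc(Br)cc1Br | intermediate
9 | 2-isopropoxy-4,4,5,5-tetramethyl-1,3,2-dioxaborolane | CC(C)OB1OC(C)(C)C(C)(C)O1 | starting material
10 | lithium (2,4-dibromophenoxy)acetylide (not isolated) | [Li]C#COc1ccc(Br)cc1Br | intermediate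
11 | lithium [(2,4-dibromophenoxy)ethynyl](isopropoxy)(pinacolato)borate (not isolated) | [Li+].CC(C)O[B-]1(C#COc2ccc(Br)cc2Br)OC(C)(C)C(C)(C)O1 | intermediate
12 | 2-[(2,4-dibromophenoxy)ethynyl]-4,4,5,5-tetramethyl-1,3,2-dioxaborolane | CC1(C)OB(C#COc2ccc(Br)cc2Br)OC1(C)C | intermediate
13 | 4,7-dibromo-5-(2,4-dibromophenoxy)-6-(4,4,5,5-tetramethyl-1,3,2-dioxaborolan-2-yl)-2-oxabicyclo[2.2.2]octa-5,7-dien-3-one (racemic, bridgeheads fixed by the bicycle, not isolated) | O=C1OC2C(Br)=CC1(Br)C(Oc1ccc(Br)cc1Br)=C2B1OC(C)(C)C(C)(C)O1 | intermediate
14 | 2-[3,5-dibromo-2-(2,4-dibromophenoxy)phenyl]-4,4,5,5-tetramethyl-1,3,2-dioxaborolane | CC1(C)OB(OC1(C)C)c1cc(Br)cc(Br)c1Oc1ccc(Br)cc1Br | intermediate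
15 | 2-[3,5-dibromo-2-(2,4-dibromophenoxy)phenoxy]-4,4,5,5-tetramethyl-1,3,2-dioxaborolane (not isolated) | CC1(C)OB(Oc2cc(Br)cc(Br)c2Oc2ccc(Br)cc2Br)OC1(C)C | intermediate
16 | 3,5-dibromo-2-(2,4-dibromophenoxy)phenol | Oc1cc(Br)cc(Br)c1Oc1ccc(Br)cc1Br | intermediate
17 | 1,5-dibromo-2-(2,4-dibromophenoxy)-3-methoxybenzene | COc1cc(Br)cc(Br)c1Oc1ccc(Br)cc1Br | target

**Total step count:** 8. **Longest linear sequence:** 7 (steps 2–8 from 2,4-dibromophenol). The pyrone branch (step 1) joins at step 6.

**Steps most likely to fail**

**Step 6.**
- Risk: regiocontrol may erode, because the ambiphilic pyrone can also react in the normal-demand sense, which would bond the boron-bearing carbon to C3. The ynol ether boronate may also oligomerise thermally before the hindered C2–C3 bond can form.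
- Fallback (sets out from 3, returns at 16): ring A is taken from a preformed arene instead of being built. The potassium salt of 3 displaces fluoride from commercial 3,5-dibromo-2-fluorobenzaldehyde (O=Cc1cc(Br)cc(Br)c1F) by nucleophilic aromatic substitution (K2CO3, DMAc, 120 °C), the formyl group activating the ortho fluoride. This should give 3,5-dibromo-2-(2,4-dibromophenoxy)benzaldehyde F1. Baeyer–Villiger oxidation (mCPBA, CH2Cl2), with migration of the aryl group that carries the ortho oxygen donor, should give 3,5-dibromo-2-(2,4-dibromophenoxy)phenyl formate F2. Methanolysis (K2CO3, MeOH) then gives phenol 16, which enters step 8.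

**Step 5.**
- Risk: the nucleophilic boron-bearing carbon may be protonated (protodeboronation). HCl may add across the polarised triple bond when the ate complex is opened, and the product may hydrolyse during isolation.
- Fallback (sets out from 8, returns at 14): silicon takes the place of boron through the cycloaddition. Lithium acetylide 10, made as in step 5, is silylated with Me3SiCl to [(2,4-dibromophenoxy)ethynyl]trimethylsilane F3, a silyl ynol ether that should tolerate water and silica. Heating F3 with pyrone 2 (PhMe, 120 °C) should follow the same orientation, since the silicon-bearing carbon is again the nucleophilic and bulky end. The reaction should pass through the silyl-substituted bridged lactone F4 to [3,5-dibromo-2-(2,4-dibromophenoxy)phenyl]trimethylsilane F5. Ipso-borodesilylation with BBr3 (CH2Cl2), directed to C1 by silicon and the ortho aryloxy group, should give dibromo[3,5-dibromo-2-(2,4-dibromophenoxy)phenyl]borane F6. Esterification with pinacol/Et3N then gives boronate 14.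

**Step 4.**
- Risk: 2,4-dibromophenoxide may be lost by anti elimination in place of bromide. tert-Butanol or tert-butoxide may add to the product, and the terminal ynol ether may oligomerise during concentration.
- Fallback (sets out from 7, returns at 12): the terminal alkyne is never handled as a discrete compound, and steps 4 and 5 collapse into one alkoxide-free operation. Compound 7 is treated with NaN(SiMe3)2 (2.2 equiv, THF, −78 → 0 °C), so that each molecule of 8 released by elimination is deprotonated at once to sodium (2,4-dibromophenoxy)acetylide F7, which is neither electrophilic nor prone to oligomerise. Addition of 9 at −78 °C gives the sodium isopropoxy(pinacolato)borate complex F8. One equivalent of HCl in Et2O then releases boronate 12.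

**Further compounds**
F1 | step 6 | 3,5-dibromo-2-(2,4-dibromophenoxy)benzaldehyde | O=Cc1cc(Br)cc(Br)c1Oc1ccc(Br)cc1Br
F2 | step 6 | 3,5-dibromo-2-(2,4-dibromophenoxy)phenyl formate | O=COc1cc(Br)cc(Br)c1Oc1ccc(Br)cc1Br
F3 | step 5 | [(2,4-dibromophenoxy)ethynyl]trimethylsilane | C[Si](C)(C)C#COc1ccc(Br)cc1Br
F4 | step 5 | 4,7-dibromo-5-(2,4-dibromophenoxy)-6-(trimethylsilyl)-2-oxabicyclo[2.2.2]octa-5,7-dien-3-one (racemic) | O=C1OC2C(Br)=CC1(Br)C(Oc1ccc(Br)cc1Br)=C2[Si](C)(C)C
F5 | step 5 | [3,5-dibromo-2-(2,4-dibromophenoxy)phenyl]trimethylsilane | C[Si](C)(C)c1cc(Br)cc(Br)c1Oc1ccc(Br)cc1Br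
F6 | step 5 | dibromo[3,5-dibromo-2-(2,4-dibromophenoxy)phenyl]borane | BrB(Br)c1cc(Br)cc(Br)c1Oc1ccc(Br)cc1Br
F7 | step 4 | sodium (2,4-dibromophenoxy)acetylide | [Na]C#COc1ccc(Br)cc1Br
F8 | step 4 | sodium [(2,4-dibromophenoxy)ethynyl](isopropoxy)(pinacolato)borate | [Na+].CC(C)O[B-]1(C#COc2ccc(Br)cc2Br)OC(C)(C)C(C)(C)O1
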